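(All runs were generated by integration with made-up constants, and the scatter is random.)

| flask | substrate | solid reagent | remark | time |
|---|---|---|---|---|
| ash | 13 mM | 16 mM | run made earlier |  |
| alder | 30 mM | 16 mM | run made earlier |  |
| cedar | 20 mM | 24 mM | run made earlier |  |
| teal | 20 mM | 16.0 mM |  | 2.0 min |
| green | 20 mM | 16.0 mM |  | 6.0 min |

| run | time / s | substrate / % | target / % | intermediate / % | isomer of the product / % |
|---|---|---|---|---|---|
| ash | 15.0 | 99.4 | 1.1 | 0.8 | 0.2 |
| ash | 40.0 | 95.0 | 1.3 | 0 | 3.7 |
| ash | 80.0 | 85.7 | 1.2 | 0 | 11.8 |
| ash | 120 | 76.6 | 1.9 | 0.4 | 22.0 |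
| alder | 10.0 | 100.1 | 0.7 | 0.2 | 0 |
| alder | 20.0 | 97.7 | 0.4 | 0.1 | 0.4 |
| alder | 50.0 | 93.5 | 1.8 | 0.8 | 4.9 |
| alder | 120 | 78.8 | 1.2 | 0.6 | 18.5 |
| cedar | 10.0 | 99.8 | 0.7 | 1.1 | 0 |
| cedar | 20.0 | 98.7 | 0.2 | 0.5 | 0.3 |
| cedar | 50.0 | 93.6 | 1.2 | 0 | 5.2 |
| cedar | 120 | 78.8 | 1.4 | 0.3 | 20.8 |

(scatter of a reading: 0.5 percentage points)

- as a solid, counted per litre of solution: solid reagent
- the numbers in the tables scatter with a standard deviation of 0.5 percentage points
- on the list of suspects stand: substrate + partner -> intermediate + by-product; intermediate <-> target; solid reagent <-> partner; intermediate <-> isomer of the product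
- at the start none of the solid reagent is in solution

* which of these there is most of at the end, counted by the substrate in it, teal (substrate / target / intermediate / isomer of the product)
* which of these there is most of at the end, counted by the substrate in it, green (substrate / target / intermediate / isomer of the product)
* amount of the one of these that there is most of at the end, in percent of the substrate charged, teal
* amount of the one of these that there is most of at the end, in percent of the substrate charged, green

The ash and alder runs start from 13 mM and 30 mM of substrate, yet at 120 s they still hold 76.6 % and 78.8 % of their charge, so the rate goes about in proportion to the substrate. The cedar run, with 24 mM of solid reagent, reads 78.8 %, so extra solid changes little. Teal lies between ash and alder, so I take their mean, 77.7 %, for its substrate at 2.0 min.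

But the early readings lag, so the fraction lost per minute is not fixed, and I read the decay from the ash run between 40.0 s and 120 s: k = 0.161 min⁻¹, the fraction of the present substrate lost per minute, on average over that stretch, a time constant of 6.21 min. At the fork, the isomer of the product holds 90.5 % of the reacted substrate in the ash run, nearly all.

So for green, carrying k on as an assumption, I reckon 40.7 % substrate and 53.7 % isomer of the product. That loss is 11.9 mM of substrate, less than the 16.0 mM of solid reagent.

The forecast says substrate at 78.3 % for teal and isomer of the product at 55 % for green, both a little above mine, holding that “the dissolved partner seems to sit near a saturation level”.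

Teal gives substrate at 77.7 % and green isomer of the product at 56.7 %, as forecast. In green the solid reagent stands at 0 % by 6.00 min, and the partner falls from 7.06 mM to 4.35 mM after 3.00 min. The substrate found at the end of green, 41.8 %, is more than the 40.3 % that k gives when carried on from the 65.5 % at 3.00 min.

    substrate + partner → intermediate + by-product (k = 0.413 M⁻¹ s⁻¹)
    intermediate ⇌ target (K = 2.40, k = 0.864 s⁻¹)
    solid reagent ⇌ partner, rate k3*(cs3 - [partner]) while solid is left; crystals form when [partner] > cs3 (solubility = 8.70 mM, k = 0.0258 s⁻¹)
    intermediate ⇌ isomer of the product (K = 210, k = 0.451 s⁻¹)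

The neighbour that is teal read at 5.0 min: k carried from 77.7 % gives 47.9 % substrate. The computed flask holds 47.1 % substrate and 51.2 % isomer of the product.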